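## Structural features

Vismiaphenone D is a benzophenone in which ring A, a hexasubstituted phloroglucinol-type benzene, is joined through one ketone carbon to ring B, a para-hydroxyphenyl group. With ring A numbered so that C1 carries the methoxy group and C4 the aroyl carbon, C2 and C6 carry 3-methylbut-2-enyl (prenyl) chains and C3 and C5 carry free hydroxyls hydrogen-bonded to the ketone. A mirror plane through C1, C4 and the carbonyl makes the two halves of ring A equivalent. There is no stereocentre and no stereogenic double bond, because each side-chain alkene ends in two methyl groups. The fragile parts are the ortho-prenyl phenol units, which close to 2,2-dimethylchromans or add HX under acid, and the electron-rich acylphloroglucinol core, which is easily oxidised as its phenoxide. The real difficulty is not the diaryl ketone but placing two prenyl groups on carbon at C2 and C6 only. An acylphloroglucinol anion is an ambident nucleophile, so direct prenylation risks O-alkylation, attack through the tertiary allyl terminus and geminal dialkylation with loss of aromaticity; the three ring A oxygens and the ring B phenol must also be told apart. The key step uses the fact that each benzylic CH2 (on C2 and C6) stands ortho to a phenolic oxygen (on C3 and C5): each pair can become an ortho-quinone methide whose exocyclic carbon accepts a 2-methylprop-1-enyl nucleophile, so both ArCH2–CH= bonds are made at carbon by construction.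

## Logic of the disconnections

17 is traced back to 16 by cutting the O–Si bond on ring B. The ring B phenol has to be masked through an aryllithium addition, an aminomethylation and a Grignard reaction, and a bulky silyl ether can be removed at the end with fluoride instead of acid. The gain is that the last step touches nothing else. The demand is a buffered, non-acidic, non-oxidising deprotection, because 17 holds two ortho-prenyl phenols.

16 is cut at both CH2–CH= bonds of the side chains, giving 11 and two equivalents of 12. The cut is made there because each CH2 is ortho to a phenol, so the electrophile can be an ortho-quinone methide and the bond can only form at the benzylic carbon. The gain is the loss of both C5 chains in one operation and a precursor with only one-carbon substituents. The demand is that quinone methide formation and capture happen twice on the same ring and that the nucleophile leaves the diaryl ketone alone.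

11 is simplified to 10 by cutting the two N–CH3 bonds. A neutral tertiary amine is easier to make and purify than a bis-salt, and the leaving group is then armed only in the step before it is used. The demand is alkylation on nitrogen and not on the phenol oxygens.

10 is cut at the two ring C–CH2 bonds (C2 and C6 of ring A), giving 8 and two equivalents of 9. These are the only unsubstituted positions of ring A, and each is ortho to a hydroxyl, ortho to the methoxy group and para to the other hydroxyl. The gain is a symmetrical benzophenone without carbon side chains. The demand is twofold electrophilic substitution on ring A only, which is why ring B must not carry a free phenol at this stage.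

8 is related to 7 by changing the two free hydroxyls into methoxymethyl ethers, and 7 to 6 by changing the ketone into a carbinol. The acetals are needed as directing groups for the C–C bond formation that follows in the backward sense, and the carbinol is what an aldehyde addition delivers. The demand is oxidation before acetal removal, since 6 would ionise at its doubly benzylic carbon under acid, and an acetal cleavage that spares the silyl ether.

6 is cut at the bond between C4 of ring A and the carbinol carbon, giving 4 (through its lithio derivative 5) and 2. C4 lies between two acetal oxygens and is the natural site of directed metalation. The gain is two simple monocyclic pieces. The demand is metalation between the two acetals and not between an acetal and the methoxy group.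

4 goes back to 3 and 2 goes back to 1 by cutting O–C (acetal) and O–Si bonds. Both are plain protections of commercial phenols. The only demand is complete bis-alkylation of 3.

## Other disconnections considered

Alternative 1: The cut goes through ring A at C3–C4 and C5–C6. One piece is the four-carbon unit C6–C1–C2–C3, which already holds both prenyl groups and the C1 methoxy group: trimethyl{[1,3-dimethoxy-7-methyl-2-(3-methylbut-2-en-1-yl)octa-1,3,6-trien-1-yl]oxy}silane A2. The other is the two-carbon unit C4–C5 with the aroyl group: 3-ethoxy-1-[4-(methoxymethoxy)phenyl]prop-2-yn-1-one A3.

- Forward step: A2 and A3 would combine in a Diels–Alder reaction. Its regiochemistry follows from the polarisation of both partners: the CH terminus of A2 is the nucleophilic end and the ethoxy-bearing alkyne carbon of A3 the electrophilic end. The adduct would expel its silylated methoxy group and enolise to [2-ethoxy-6-hydroxy-4-methoxy-3,5-bis(3-methylbut-2-en-1-yl)phenyl][4-(methoxymethoxy)phenyl]methanone A1.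
- In its favour: all six substituents of ring A are placed by the cycloaddition, so no selective substitution on an arene is needed. The key step makes two skeletal bonds and the ring in one operation.
- Against it here: A1 carries an ethyl ether where the target needs the C5 hydroxyl. A Lewis-acid dealkylation (BCl3, assisted by chelation to the ketone) would have to be run on a compound with two acid-sensitive prenyl groups next to phenol oxygens, and the ring B acetal must also come off under acid. A2 is a tetrasubstituted, doubly prenylated diene whose preparation (C-prenylations of a β-keto ester, enol ether formation, γ-deprotonation and silylation, with geometry at the CH terminus to control) is a multistep problem of its own. A3 is a moisture-sensitive ynol ether.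
- Comparison: on structure, Alternative 1 is the better plan for fixing the oxygen pattern, because it needs no regioselective metalation, and it equals the chosen plan in skeletal bonds formed by the key step (two). On mechanism, the cycloaddition of a hindered 2,4-disubstituted diene is less predictable than capture of a quinone methide by a Grignard reagent, and the end game is harsher than a fluoride desilylation. On step economy, making A2 and A3 and then removing two different ethers should need more steps than the nine of the chosen route.

Alternative 2: The cut is at the C4–carbonyl bond and the C5–O bond.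

- Forward step: fluoride (CsF) would release the aryne 1-methoxy-3-(methoxymethoxy)-2,6-bis(3-methylbut-2-en-1-yl)-4,5-didehydrobenzene A7 from 5-methoxy-3-(methoxymethoxy)-4,6-bis(3-methylbut-2-en-1-yl)-2-(trimethylsilyl)phenyl trifluoromethanesulfonate A5. The carboxylate of 4-(methoxymethoxy)benzoic acid A6 would add at C5, the aryne carbon remote from the C3 acetal oxygen, so that the carbanion developing at C4 is stabilised inductively. That carbanion would then attack the ester carbonyl and move the acyl group from oxygen to carbon, giving [2-hydroxy-4-methoxy-6-(methoxymethoxy)-3,5-bis(3-methylbut-2-en-1-yl)phenyl][4-(methoxymethoxy)phenyl]methanone A4.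
- In its favour: the ketone and its ortho hydroxyl arise together, late and under nearly neutral conditions, with no organolithium or Grignard reagent. The assembly is convergent.
- Against it here: A5 is a hexasubstituted benzene that already carries both prenyl groups. The hardest problem of the target, twofold C-prenylation of a phloroglucinol, is therefore moved into the preparation of A5 and is not solved by the key step. Installing the ortho silyl and triflate groups on so crowded a ring adds further steps. In A7 the prenyl group on C6 crowds the carbon that oxygen must attack and offers an alkene with allylic hydrogens for intramolecular ene or cycloaddition pathways. A4 needs two acetals removed under acid in the presence of ortho-prenyl phenols, with the risk of chroman formation.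
- Comparison: on structure, Alternative 2 is the equal or the better for the benzophenone linkage (one operation instead of addition followed by oxidation), but it contributes nothing to the prenyl groups, which the chosen plan introduces last and at fixed positions. On mechanism, the regiochemistry of aryne capture rests on the inductive bias of one acetal substituent, whereas the chosen key step has no regiochemical choice to make. On step economy, the route to A5 alone should be longer than the whole chosen route.

Alternative 3: The cut is at the C4–C5 bond of ring A, leading back to 4-methoxy-6-{2-[4-(methoxymethoxy)phenyl]-2-oxoethyl}-3,5-bis(3-methylbut-2-en-1-yl)-2H-pyran-2-one A9, a masked tetraketide.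

- Forward step: Mg(OMe)2 in methanol would open the lactone at its carbonyl to a methyl ester (future C5). The CH2 between the two ketone carbonyls (future C4), held as a magnesium chelate, would attack that ester in a Claisen condensation and, after tautomerisation, give [2,6-dihydroxy-4-methoxy-3,5-bis(3-methylbut-2-en-1-yl)phenyl][4-(methoxymethoxy)phenyl]methanone A8.
- In its favour: the plan follows the biosynthetic logic. A8 emerges with exactly the ring A pattern of the target, both hydroxyls free and the methyl ether fixed by the pyranone, and needs only one deprotection.
- Against it here: A9 must carry two prenyl groups on the pyranone and an aroylmethyl side chain. Its preparation is long and brings back C- versus O-alkylation problems at the pyranone stage. A 4-methoxypyranone opens less readily than a 4-hydroxypyranone. The opened chain can return to the lactone or close to a 4-pyranone instead of undergoing the Claisen condensation. The acetal on ring B of A8 would have to be removed with acid next to two prenyl phenols (a silyl ether would be the better choice there).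
- Comparison: on structure, Alternative 3 is the equal of the chosen plan in the number of steps after the key step (one) and the better in that the position of the methyl ether depends on no selective reaction. On mechanism, the cyclisation has competing modes of closure, whereas the quinone methide capture has only the 1,4 versus 1,2 question. On step economy, the preparation of A9 should outweigh the short end game.

Key step: step 8

Assumption: 12 is used as the commercial THF solution, titrated before use (it can equally be made from 1-bromo-2-methylprop-1-ene and magnesium turnings in THF). 6 is racemic and its only stereocentre disappears in step 4. The structures of 11, 16 and 17 agree with each other atom by atom (OMe on C1, carbon substituents on C2 and C6, OH on C3 and C5, aroyl on C4). Where a step consumes two equivalents of a reagent or of a numbered compound, this is stated in the step.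

## Steps

Step 1
Reactants: 1 4-hydroxybenzaldehyde
Product: 2 4-{[tri(propan-2-yl)silyl]oxy}benzaldehyde
Conditions: TIPSCl, imidazole, DMF, rt
Reagents that add atoms: chlorotri(propan-2-yl)silane, CC(C)[Si](Cl)(C(C)C)C(C)C
Why: Silylation of a phenol with a silyl chloride and imidazole; the aldehyde is inert, and the bulky aryl silyl ether should later withstand the aryllithium, methanolic acid and the Grignard reagent.

Step 2
Reactants: 3 5-methoxyresorcinol (5-methoxybenzene-1,3-diol)
Product: 4 1-methoxy-3,5-bis(methoxymethoxy)benzene
Conditions: MOMCl (2.5 equiv), i-Pr2NEt, CH2Cl2, 0 °C → rt
Reagents that add atoms: chloro(methoxy)methane (two equivalents, one per hydroxyl), COCCl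
Why: O-Alkylation of both phenols by the reactive α-chloro ether (acetal formation); the two acetals serve as directing groups for the next step and are removable with mild acid.

Step 3
Reactants: 4 1-methoxy-3,5-bis(methoxymethoxy)benzene; 2 4-{[tri(propan-2-yl)silyl]oxy}benzaldehyde
Product: 6 racemic [4-methoxy-2,6-bis(methoxymethoxy)phenyl]{4-[tri(propan-2-yl)silyloxy]phenyl}methanol, via aryllithium 5 (not isolated)
Conditions: n-BuLi, THF, 0 °C; then 2, −78 → 0 °C; aq. NH4Cl
Reagents that add atoms: none
Why: Directed ortho-metalation: the ring CH between the two chelating acetal oxygens is the most acidic and best coordinated site (an acetal oxygen directs more strongly than a methoxy group), and 5 then adds 1,2 to the aldehyde. The carbinol stereocentre forms without control (racemic) and is removed in step 4.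

Step 4
Reactants: 6 racemic [4-methoxy-2,6-bis(methoxymethoxy)phenyl]{4-[tri(propan-2-yl)silyloxy]phenyl}methanol
Product: 7 [4-methoxy-2,6-bis(methoxymethoxy)phenyl]{4-[tri(propan-2-yl)silyloxy]phenyl}methanone
Conditions: Dess–Martin periodinane, NaHCO3, CH2Cl2, 0 °C → rt
Reagents that add atoms: none
Why: Dess–Martin oxidation of a secondary diaryl carbinol to the ketone; the bicarbonate buffer keeps the easily ionised, doubly benzylic carbinol and the acetals away from acid, and the silyl ether is untouched.

Step 5
Reactants: 7 [4-methoxy-2,6-bis(methoxymethoxy)phenyl]{4-[tri(propan-2-yl)silyloxy]phenyl}methanone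
Product: 8 (2,6-dihydroxy-4-methoxyphenyl){4-[tri(propan-2-yl)silyloxy]phenyl}methanone
Conditions: HCl (1.25 M in MeOH), THF, 0 °C → rt
Reagents that add atoms: none
Why: Acid-catalysed acetal exchange with methanol; acetals ortho to a carbonyl cleave easily, the formaldehyde unit is carried off as its dimethyl acetal and so cannot bridge two electron-rich rings, and the hindered silyl ether on the electron-poor ring B should solvolyse much more slowly.

Step 6
Reactants: 8 (2,6-dihydroxy-4-methoxyphenyl){4-[tri(propan-2-yl)silyloxy]phenyl}methanone; 9 N,N-dimethylmethaniminium iodide (dimethylmethylideneammonium iodide), two equivalents consumed, one at each free ring position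
Product: 10 {3,5-bis[(dimethylamino)methyl]-2,6-dihydroxy-4-methoxyphenyl}{4-[tri(propan-2-yl)silyloxy]phenyl}methanone
Conditions: 9 (2.5 equiv), Et3N, CH2Cl2, 0 °C → rt; aq. NaHCO3
Reagents that add atoms: N,N-dimethylmethaniminium iodide (the second equivalent of 9, which supplies the second CH2NMe2 group), C[N+](C)=C.[I-]
Why: Twofold Mannich aminomethylation (electrophilic aromatic substitution by a preformed iminium ion), in which each of the two equivalents of 9 delivers one CH2NMe2 group and the proton it displaces is taken up by Et3N. The two free positions of ring A are each ortho to a hydroxyl and to the methoxy group and para to the other hydroxyl, whereas ring B has no free phenol and is deactivated by the carbonyl, and the slight excess of 9 keeps the iminium ion the dominant electrophile so that both positions are substituted.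

Step 7
Reactants: 10 {3,5-bis[(dimethylamino)methyl]-2,6-dihydroxy-4-methoxyphenyl}{4-[tri(propan-2-yl)silyloxy]phenyl}methanone
Product: 11 [4,6-dihydroxy-2-methoxy-5-{4-[tri(propan-2-yl)silyloxy]benzoyl}-1,3-phenylene]bis(N,N,N-trimethylmethanaminium) diiodide
Conditions: MeI (excess), THF, rt, dark; filtration
Reagents that add atoms: iodomethane (two equivalents, one per nitrogen), CI
Why: Menshutkin quaternisation of the two tertiary benzylic amines; without added base the carbonyl-chelated phenols are poor nucleophiles, and the bis-salt should precipitate from THF, which takes it out of further reaction.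

Step 8
Reactants: 11 [4,6-dihydroxy-2-methoxy-5-{4-[tri(propan-2-yl)silyloxy]benzoyl}-1,3-phenylene]bis(N,N,N-trimethylmethanaminium) diiodide; 12 bromo(2-methylprop-1-en-1-yl)magnesium (2-methylprop-1-enylmagnesium bromide), two equivalents incorporated, further equivalents consumed as base
Product: 16 [2,6-dihydroxy-4-methoxy-3,5-bis(3-methylbut-2-en-1-yl)phenyl]{4-[tri(propan-2-yl)silyloxy]phenyl}methanone, via first ortho-quinone methide 13 (not isolated), via monoprenylated ammonium salt 14 (not isolated), via second ortho-quinone methide 15 (not isolated)
Conditions: 11 (suspension in THF) added to Me2C=CHMgBr (8 equiv), THF, −40 °C → rt; aq. NH4Cl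
Reagents that add atoms: bromo(2-methylprop-1-en-1-yl)magnesium (the second equivalent of 12, which supplies the second alkenyl group), CC(C)=C[Mg]Br
Why: The first two equivalents of the Grignard reagent deprotonate the hydroxyls on C3 and C5; one magnesium phenoxide then expels trimethylamine from the neighbouring benzylic carbon (1,4-elimination) to give ortho-quinone methide 13, whose exocyclic CH2 is attacked by the metal-bearing carbon of the alkenyl reagent, restoring the aromatic phenoxide in 14. The same elimination–addition sequence on the other side of the methoxy group passes through 15, takes up a second alkenyl group and should give 16 after protonation. The closest known reaction type is the 1,4-addition of Grignard reagents to ortho-quinone methides released by base from ortho-hydroxybenzyl trimethylammonium salts (Mannich base methiodides). No ring is closed and no stereocentre is formed; the trisubstituted alkene is delivered intact by the reagent and, ending in two methyl groups, has no geometry to control. The selectivity needed is conjugate addition to the quinone methide in preference to 1,2-addition at the diaryl ketone: the ketone lies between two ortho magnesium phenoxides and is therefore a chelated, twisted, vinylogous carboxylate of low electrophilicity, whereas addition to the quinone methide regains aromaticity. Because the electrophilic carbon is the benzylic CH2 itself, O-alkylation, bond formation through the tertiary allyl terminus and geminal dialkylation with loss of aromaticity have no pathway. Inverse addition keeps the nucleophile in excess over each quinone methide, so that self-condensation of the quinone methide should be outpaced, and the hindered aryl silyl ether is not attacked by the reagent.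

Step 9
Reactants: 16 [2,6-dihydroxy-4-methoxy-3,5-bis(3-methylbut-2-en-1-yl)phenyl]{4-[tri(propan-2-yl)silyloxy]phenyl}methanone
Product: 17 vismiaphenone D, [2,6-dihydroxy-4-methoxy-3,5-bis(3-methylbut-2-en-1-yl)phenyl](4-hydroxyphenyl)methanone
Conditions: Bu4NF, AcOH, THF, 0 °C
Reagents that add atoms: none
Why: Fluoride-induced cleavage of an aryl silyl ether, driven by the Si–F bond and the good leaving ability of the para-acyl phenoxide; the acetic acid buffer avoids a strongly basic medium for the oxidisable acylphloroglucinol, and no strong acid is present that could cyclise the ortho-prenyl phenols to chromans.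

## Compound list

1 | 4-hydroxybenzaldehyde | O=Cc1ccc(O)cc1 | starting material
2 | 4-{[tri(propan-2-yl)silyl]oxy}benzaldehyde | O=Cc1ccc(O[Si](C(C)C)(C(C)C)C(C)C)cc1 | intermediate
3 | 5-methoxyresorcinol (5-methoxybenzene-1,3-diol) | COc1cc(O)cc(O)c1 | starting material
4 | 1-methoxy-3,5-bis(methoxymethoxy)benzene | COCOc1cc(OC)cc(OCOC)c1 | intermediate
5 | [4-methoxy-2,6-bis(methoxymethoxy)phenyl]lithium | [Li]c1c(OCOC)cc(OC)cc1OCOC | intermediate (not isolated)
6 | racemic [4-methoxy-2,6-bis(methoxymethoxy)phenyl]{4-[tri(propan-2-yl)silyloxy]phenyl}methanol | COCOc1cc(OC)cc(OCOC)c1C(O)c1ccc(O[Si](C(C)C)(C(C)C)C(C)C)cc1 | intermediate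
7 | [4-methoxy-2,6-bis(methoxymethoxy)phenyl]{4-[tri(propan-2-yl)silyloxy]phenyl}methanone | COCOc1cc(OC)cc(OCOC)c1C(=O)c1ccc(O[Si](C(C)C)(C(C)C)C(C)C)cc1 | intermediate
8 | (2,6-dihydroxy-4-methoxyphenyl){4-[tri(propan-2-yl)silyloxy]phenyl}methanone | COc1cc(O)c(C(=O)c2ccc(O[Si](C(C)C)(C(C)C)C(C)C)cc2)c(O)c1 | intermediate
9 | N,N-dimethylmethaniminium iodide (dimethylmethylideneammonium iodide) | C[N+](C)=C.[I-] | starting material
10 | {3,5-bis[(dimethylamino)methyl]-2,6-dihydroxy-4-methoxyphenyl}{4-[tri(propan-2-yl)silyloxy]phenyl}methanone | COc1c(CN(C)C)c(O)c(C(=O)c2ccc(O[Si](C(C)C)(C(C)C)C(C)C)cc2)c(O)c1CN(C)C | intermediate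
11 | [4,6-dihydroxy-2-methoxy-5-{4-[tri(propan-2-yl)silyloxy]benzoyl}-1,3-phenylene]bis(N,N,N-trimethylmethanaminium) diiodide | COc1c(C[N+](C)(C)C)c(O)c(C(=O)c2ccc(O[Si](C(C)C)(C(C)C)C(C)C)cc2)c(O)c1C[N+](C)(C)C.[I-].[I-] | intermediate
12 | bromo(2-methylprop-1-en-1-yl)magnesium (2-methylprop-1-enylmagnesium bromide) | CC(C)=C[Mg]Br | starting material
13 | first ortho-quinone methide: 1-[6-hydroxy-2-methoxy-3-methylidene-4-oxo-5-{4-[tri(propan-2-yl)silyloxy]benzoyl}cyclohexa-1,5-dien-1-yl]-N,N,N-trimethylmethanaminium iodide, formed from 11 by loss of one trimethylamine (drawn O-protonated; magnesium-bound in the flask) | C=C1C(=O)C(C(=O)c2ccc(O[Si](C(C)C)(C(C)C)C(C)C)cc2)=C(O)C(C[N+](C)(C)C)=C1OC.[I-] | intermediate (not isolated)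
14 | monoprenylated ammonium salt: 1-[2,4-dihydroxy-6-methoxy-5-(3-methylbut-2-en-1-yl)-3-{4-[tri(propan-2-yl)silyloxy]benzoyl}phenyl]-N,N,N-trimethylmethanaminium iodide (drawn O-protonated; magnesium phenoxide in the flask) | COc1c(CC=C(C)C)c(O)c(C(=O)c2ccc(O[Si](C(C)C)(C(C)C)C(C)C)cc2)c(O)c1C[N+](C)(C)C.[I-] | intermediate (not isolated)
15 | second ortho-quinone methide: 3-hydroxy-5-methoxy-6-methylidene-4-(3-methylbut-2-en-1-yl)-2-{4-[tri(propan-2-yl)silyloxy]benzoyl}cyclohexa-2,4-dien-1-one, formed from 14 by loss of trimethylamine (drawn O-protonated; magnesium-bound in the flask) | C=C1C(=O)C(C(=O)c2ccc(O[Si](C(C)C)(C(C)C)C(C)C)cc2)=C(O)C(CC=C(C)C)=C1OC | intermediate (not isolated)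
16 | [2,6-dihydroxy-4-methoxy-3,5-bis(3-methylbut-2-en-1-yl)phenyl]{4-[tri(propan-2-yl)silyloxy]phenyl}methanone | COc1c(CC=C(C)C)c(O)c(C(=O)c2ccc(O[Si](C(C)C)(C(C)C)C(C)C)cc2)c(O)c1CC=C(C)C | intermediate
17 | vismiaphenone D, [2,6-dihydroxy-4-methoxy-3,5-bis(3-methylbut-2-en-1-yl)phenyl](4-hydroxyphenyl)methanone | COc1c(CC=C(C)C)c(O)c(C(=O)c2ccc(O)cc2)c(O)c1CC=C(C)C | target

## Step count and least certain steps

Total step count: 9. Longest linear sequence: 8 steps (3 → 17 through steps 2 to 9; the branch from 1 is equally long through steps 1 and 3 to 9).

Step 8 (key step). The most likely failures are 1,2-addition of the reagent to the diaryl ketone, stalling after the first prenylation because the acyl-stabilised magnesium phenoxide pushes out the second trimethylamine only slowly, and self-condensation of a quinone methide when the poorly soluble bis-salt reacts heterogeneously. The fallback changes the way the side chains are built and uses only established reactions. It sets out from 8 and comes back to the route at 16. Both phenols of 8 would be allylated (allyl bromide, K2CO3, acetone, 50 °C) to [4-methoxy-2,6-bis(prop-2-en-1-yloxy)phenyl]{4-[tri(propan-2-yl)silyloxy]phenyl}methanone F1. A twofold aromatic Claisen rearrangement (N,N-diethylaniline, 190 °C) can only go to the one free ortho position of each ether and should give [2,6-dihydroxy-4-methoxy-3,5-di(prop-2-en-1-yl)phenyl]{4-[tri(propan-2-yl)silyloxy]phenyl}methanone F2. Cross-metathesis of F2 with 2-methylbut-2-ene (second-generation Grubbs catalyst, (H2IMes)(PCy3)Cl2Ru=CHPh, CH2Cl2, 40 °C) would turn each allyl group into a prenyl group and deliver 16.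

Step 3. Metalation may also take place at the ring positions between an acetal and the methoxy group (two such sites against one), which would lead to a regioisomeric carbinol; the electron-rich carbinol can also ionise during work-up. The fallback removes the regiochemical question by using a threefold symmetric ring. It sets out from 2 and comes back at 8. Benzene-1,3,5-triol (phloroglucinol) F3 would be converted with MOMCl and NaH in DMF into 1,3,5-tris(methoxymethoxy)benzene F4. Lithiation of F4 with n-BuLi, in which all three ring positions are equivalent, would give [2,4,6-tris(methoxymethoxy)phenyl]lithium F5, and its addition to 2 would give the racemic carbinol {4-[tri(propan-2-yl)silyloxy]phenyl}[2,4,6-tris(methoxymethoxy)phenyl]methanol F6. Dess–Martin oxidation would then give {4-[tri(propan-2-yl)silyloxy]phenyl}[2,4,6-tris(methoxymethoxy)phenyl]methanone F7, and methanolic HCl would give {4-[tri(propan-2-yl)silyloxy]phenyl}(2,4,6-trihydroxyphenyl)methanone F8. Monomethylation of F8 with one equivalent of Me2SO4 and K2CO3 in acetone should take place at the para hydroxyl, the only one not hydrogen-bonded to the ketone and the most acidic, to give 8.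

Step 5. The acid may partly cleave the silyl ether along with the acetals, or the released formaldehyde equivalent may bridge two molecules of the electron-rich product if methanol does not trap it fast enough. The fallback gives up selectivity in the deprotection and restores it afterwards. It sets out from 7 and comes back at 8. Hot aqueous HCl in methanol would remove both acetals and the silyl group to give (2,6-dihydroxy-4-methoxyphenyl)(4-hydroxyphenyl)methanone F9. Silylation of F9 with one equivalent of TIPSCl and imidazole in CH2Cl2 at 0 °C should occur only at the ring B hydroxyl, since the two ring A hydroxyls are chelated to the carbonyl and flanked by it, and so return 8.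

Step 7. The Mannich base may exist partly as a phenoxide–ammonium zwitterion, so that methylation on oxygen competes with quaternisation, and the bis-salt may lose trimethylamine on handling and oligomerise through quinone methides. The fallback replaces the ammonium leaving group by acetate. It sets out from 10 and comes back at 16. Heating 10 in acetic anhydride (amine–acetate exchange with acetylation of the phenols) would give [3,5-bis(acetoxymethyl)-2,6-diacetoxy-4-methoxyphenyl]{4-[tri(propan-2-yl)silyloxy]phenyl}methanone F10. With an excess of 12 in THF the aryl acetates of F10 would be cleaved to magnesium phenoxides, which expel the benzylic acetates, and the quinone methides so formed would take up the alkenyl group as in step 8 to give 16.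

## Further compounds

F1 | step 8 | [4-methoxy-2,6-bis(prop-2-en-1-yloxy)phenyl]{4-[tri(propan-2-yl)silyloxy]phenyl}methanone | COc1cc(OCC=C)c(C(=O)c2ccc(O[Si](C(C)C)(C(C)C)C(C)C)cc2)c(OCC=C)c1
F2 | step 8 | [2,6-dihydroxy-4-methoxy-3,5-di(prop-2-en-1-yl)phenyl]{4-[tri(propan-2-yl)silyloxy]phenyl}methanone | COc1c(CC=C)c(O)c(C(=O)c2ccc(O[Si](C(C)C)(C(C)C)C(C)C)cc2)c(O)c1CC=C
F3 | step 3 | benzene-1,3,5-triol (phloroglucinol) | Oc1cc(O)cc(O)c1
F4 | step 3 | 1,3,5-tris(methoxymethoxy)benzene | COCOc1cc(OCOC)cc(OCOC)c1
F5 | step 3 | [2,4,6-tris(methoxymethoxy)phenyl]lithium | [Li]c1c(OCOC)cc(OCOC)cc1OCOC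
F6 | step 3 | racemic {4-[tri(propan-2-yl)silyloxy]phenyl}[2,4,6-tris(methoxymethoxy)phenyl]methanol | COCOc1cc(OCOC)c(C(O)c2ccc(O[Si](C(C)C)(C(C)C)C(C)C)cc2)c(OCOC)c1
F7 | step 3 | {4-[tri(propan-2-yl)silyloxy]phenyl}[2,4,6-tris(methoxymethoxy)phenyl]methanone | COCOc1cc(OCOC)c(C(=O)c2ccc(O[Si](C(C)C)(C(C)C)C(C)C)cc2)c(OCOC)c1
F8 | step 3 | {4-[tri(propan-2-yl)silyloxy]phenyl}(2,4,6-trihydroxyphenyl)methanone | Oc1cc(O)c(C(=O)c2ccc(O[Si](C(C)C)(C(C)C)C(C)C)cc2)c(O)c1
F9 | step 5 | (2,6-dihydroxy-4-methoxyphenyl)(4-hydroxyphenyl)methanone | COc1cc(O)c(C(=O)c2ccc(O)cc2)c(O)c1
F10 | step 7 | [3,5-bis(acetoxymethyl)-2,6-diacetoxy-4-methoxyphenyl]{4-[tri(propan-2-yl)silyloxy]phenyl}methanone | COc1c(COC(C)=O)c(OC(C)=O)c(C(=O)c2ccc(O[Si](C(C)C)(C(C)C)C(C)C)cc2)c(OC(C)=O)c1COC(C)=O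
A1 | alternative 1 | [2-ethoxy-6-hydroxy-4-methoxy-3,5-bis(3-methylbut-2-en-1-yl)phenyl][4-(methoxymethoxy)phenyl]methanone | CCOc1c(CC=C(C)C)c(OC)c(CC=C(C)C)c(O)c1C(=O)c1ccc(OCOC)cc1
A2 | alternative 1 | trimethyl{[1,3-dimethoxy-7-methyl-2-(3-methylbut-2-en-1-yl)octa-1,3,6-trien-1-yl]oxy}silane | COC(O[Si](C)(C)C)=C(CC=C(C)C)C(OC)=CCC=C(C)C
A3 | alternative 1 | 3-ethoxy-1-[4-(methoxymethoxy)phenyl]prop-2-yn-1-one | CCOC#CC(=O)c1ccc(OCOC)cc1
A4 | alternative 2 | [2-hydroxy-4-methoxy-6-(methoxymethoxy)-3,5-bis(3-methylbut-2-en-1-yl)phenyl][4-(methoxymethoxy)phenyl]methanone | COCOc1ccc(cc1)C(=O)c1c(O)c(CC=C(C)C)c(OC)c(CC=C(C)C)c1OCOC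
A5 | alternative 2 | 5-methoxy-3-(methoxymethoxy)-4,6-bis(3-methylbut-2-en-1-yl)-2-(trimethylsilyl)phenyl trifluoromethanesulfonate | COCOc1c([Si](C)(C)C)c(OS(=O)(=O)C(F)(F)F)c(CC=C(C)C)c(OC)c1CC=C(C)C
A6 | alternative 2 | 4-(methoxymethoxy)benzoic acid | COCOc1ccc(cc1)C(=O)O
A7 | alternative 2 | 1-methoxy-3-(methoxymethoxy)-2,6-bis(3-methylbut-2-en-1-yl)-4,5-didehydrobenzene | COCOC1=C(CC=C(C)C)C(OC)=C(CC=C(C)C)C#C1
A8 | alternative 3 | [2,6-dihydroxy-4-methoxy-3,5-bis(3-methylbut-2-en-1-yl)phenyl][4-(methoxymethoxy)phenyl]methanone | COCOc1ccc(cc1)C(=O)c1c(O)c(CC=C(C)C)c(OC)c(CC=C(C)C)c1O
A9 | alternative 3 | 4-methoxy-6-{2-[4-(methoxymethoxy)phenyl]-2-oxoethyl}-3,5-bis(3-methylbut-2-en-1-yl)-2H-pyran-2-one | COCOc1ccc(cc1)C(=O)CC1=C(CC=C(C)C)C(OC)=C(CC=C(C)C)C(=O)O1
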